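**Plan**

Numbering of the core: C1 ketone, C2=C3 enone (methyl on C3), C4 and C11 the cyclobutane CH groups that flank the enone, C5 the cyclobutane CH beside gem-dimethyl C6, C7 (angelate), C8, C9 (isovalerate), C10 the methylated quaternary cyclobutane carbon; on the seven-membered ring C5–C6–C7–C8–C9–C10–C11 the face that carries C4 is called α, the other β.
Enabling feature: C4 spans C10 and C5, the two ring neighbours of C11 in that seven-membered ring, so a cyclopropane carbon C4 fused on the C11–C5 bond can slip from C11 to C10; this turns the cyclopropane into the cyclobutane C11–C10–C4–C5 and creates the quaternary C10 and the C9 carbinol in one event.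
Retrosynthetic cuts: both ester C–O bonds; C1–C2 (carbonyl-ene) and C11–C1 (one-carbon homologation) of the cyclohexenone; C4–C10 together with C9–O (epoxide-triggered 1,2-shift); C4–C5 and C4–C11 (carbene addition to an enol silane); C7–O (epoxide of eucarvone).
Forward order: seven-membered ring from carvone through eucarvone, cyclopropane by rhodium-carbene addition, cyclobutane by ring expansion, cyclohexenone last by Wittig homologation and type-two carbonyl-ene closure; the C9 ester is attached after the ring expansion, the C7 ester near the end.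
Stereochemistry: a Jacobsen–Katsuki epoxidation installs a relay β-oxygen at C7 whose silyl ether sends the carbene to the α face (C4, C5); the β cyclopropanol hydroxyl directs the epoxide (C9) and the anti 1,2-shift fixes C10; the relay carbinol is then oxidised and reset to the α-alcohol by reagent-controlled CBS reduction, so the final C7 configuration does not depend on the carbene step; C11–H comes from aldehyde equilibration and the ring closure.

Key step: step 11

Assumption: the (S,S)-salen manganese catalyst is taken to give the (4S,5R)-epoxide, by analogy with 2,2-dimethylchromenes; if the sense is the reverse, the (R,R)-catalyst is used and nothing else changes.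

**Route**

Step 1
Reactants: 1 (R)-(−)-carvone
Product: 2 carvone hydrobromide, (5R)-5-(2-bromopropan-2-yl)-2-methylcyclohex-2-en-1-one
Conditions: HBr (33% in AcOH), 0 °C
Reagents that add atoms: hydrogen bromide, Br
Why: Markovnikov hydrobromination of the electron-rich isopropenyl alkene gives the tertiary bromide while the acyl-deactivated ring alkene is left alone; the stereocentre is lost in the next step.

Step 2
Reactants: 2 carvone hydrobromide
Product: 4 eucarvone (2,6,6-trimethylcyclohepta-2,4-dien-1-one), via car-3-en-2-one 3 (not isolated)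
Conditions: KOH, MeOH, 0 °C to reflux
Reagents that add atoms: none
Why: Intramolecular enolate alkylation by the tertiary bromide (3-exo-tet) gives the carenone, whose dienolate opens by norcaradiene-to-cycloheptatriene electrocyclisation and reprotonates to the achiral conjugated dienone (the classical eucarvone preparation).

Step 3
Reactants: 4 eucarvone
Product: 5 (4S,5R)-4,5-epoxy-2,6,6-trimethylcyclohept-2-en-1-one (epoxide on C7–C8 of the core)
Conditions: (S,S)-(salen)MnCl [chloro manganese complex of (S,S)-N,N'-bis(3,5-di-tert-butylsalicylidene)cyclohexane-1,2-diamine] (5 mol%), mCPBA, N-methylmorpholine N-oxide, CH2Cl2, −78 °C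
Reagents that add atoms: mCPBA, O=C(OO)c1cccc(Cl)c1
Why: Jacobsen–Katsuki epoxidation should select the cis-disubstituted, electron-richer γ,δ-alkene next to the quaternary carbon (the 2,2-dimethylchromene pattern) over the deactivated trisubstituted α,β-alkene, the chiral manganese-oxo species choosing the enantioface and so setting C7 and C8.

Step 4
Reactants: 5 epoxy enone
Product: 6 (5S)-5-hydroxy-2,6,6-trimethylcyclohept-2-en-1-one (C7 carbinol of the core)
Conditions: Pd2(dba)3·CHCl3 (2.5 mol%), n-Bu3P (10 mol%), HCO2H, Et3N, dioxane, rt
Reagents that add atoms: none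
Why: Zerovalent palladium ionises the allylic C8–O bond to a π-allyl complex and formate delivers hydride to C8, the terminus remote from the carbonyl (palladium-catalysed formate hydrogenolysis of an alkenyl epoxide), so the enone stays conjugated and the C7–O bond keeps its configuration.

Step 5
Reactants: 6 hydroxy enone
Product: 7 (5S)-5-(tert-butyldimethylsilyloxy)-2,6,6-trimethylcyclohept-2-en-1-one
Conditions: TBSOTf, 2,6-lutidine, CH2Cl2, −78 to 0 °C
Reagents that add atoms: tert-butyldimethylsilyl triflate, CC(C)(C)[Si](C)(C)OS(=O)(=O)C(F)(F)F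
Why: Silyl triflate silylation copes with the hindered secondary alcohol beside the quaternary carbon, and the weak hindered base does not enolise the enone.

Step 6
Reactants: 7 silyloxy enone
Product: 9 kinetic trimethylsilyl dienol ether (C11–OTMS; C11=C5; C9=C10), via lithium dienolate 8 (not isolated)
Conditions: LDA, THF, −78 °C; then TMSCl, −78 to 0 °C
Reagents that add atoms: chlorotrimethylsilane, C[Si](C)(C)Cl
Why: Kinetic deprotonation of an enone by lithium diisopropylamide takes the α' methylene C5 (cross-conjugated enolate, as with isophorone) and not the γ position C8, and O-silylation traps it as the 2-silyloxy-1,3-diene.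

Step 7
Reactants: 9 silyl dienol ether; 10 ethyl diazoacetate
Product: 11 siloxycyclopropane ester (cyclopropane C11–C5–C4 on the α face, trans to the C7 silyloxy group; ester exo on C4)
Conditions: Rh2(OAc)4 (1 mol%), CH2Cl2, rt, slow addition of 10
Reagents that add atoms: ethyl diazoacetate (10), CCOC(=O)C=[N+]=[N-]
Why: Rhodium-carbene cyclopropanation of a silyl enol ether should take the most electron-rich alkene C11=C5, approach C5 from the α face because the β silyloxy group on C7 screens the other face across the quaternary C6, and place the ester exo, away from the ring and the C6 methyls, which sets C11, C5 and C4.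

Step 8
Reactants: 11 cyclopropane ester; 12 methylmagnesium bromide
Product: 14 tertiary alcohol (C4–C(CH3)2OH), via methyl ketone 13 (not isolated)
Conditions: 12 (3 equiv), THF, −78 to 0 °C; aq NH4Cl
Reagents that add atoms: methylmagnesium bromide (12), C[Mg]Br
Why: Double Grignard addition to the ester builds the dimethylcarbinol C3 and removes the acceptor, so the siloxycyclopropane is no longer prone to retro-aldol opening; no stereocentre is touched.

Step 9
Reactants: 14 tertiary alcohol
Product: 15 triethylsilyl ether of 14
Conditions: TESOTf, 2,6-lutidine, CH2Cl2, −78 °C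
Reagents that add atoms: triethylsilyl triflate, CC[Si](CC)(CC)OS(=O)(=O)C(F)(F)F
Why: Buffered silyl triflate silylation caps the tertiary hydroxyl, which would otherwise attack the C10 epoxide carbon (tetrahydrofuran formation) or compete as a directing group in the key step.

Step 10
Reactants: 15 tris-silyl ether
Product: 16 cyclopropanol, 5β-(tert-butyldimethylsilyloxy)-2,6,6-trimethyl-8-exo-[2-(triethylsilyloxy)propan-2-yl]bicyclo[5.1.0]oct-2-en-1β-ol
Conditions: K2CO3, MeOH, 0 °C
Reagents that add atoms: none
Why: Mild methanolysis cleaves only the trimethylsilyl ether, the triethylsilyl and tert-butyldimethylsilyl ethers being much slower, and with no acceptor on the ring the free cyclopropanol should not open.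

Step 11
Reactants: 16 cyclopropanol
Product: 18 cyclobutanone, 2β-hydroxy-4β-(tert-butyldimethylsilyloxy)-1,5,5-trimethyl-7-[2-(triethylsilyloxy)propan-2-yl]bicyclo[4.1.1]octan-8-one (C4 substituent anti to the four-carbon bridge), via epoxy cyclopropanol 17 (not isolated)
Conditions: VO(acac)2 (5 mol%), t-BuOOH (1.3 equiv, in decane), CH2Cl2, 0 °C to rt, under argon
Reagents that add atoms: tert-butyl hydroperoxide, CC(C)(C)OO
Why: The vanadium-bound cyclopropanolate on C11 delivers the peroxide oxygen to its own (β) face of the allylic C9=C10 alkene to give epoxy alcohol 17, whose tertiary C10–O bond then ionises with help from the antiperiplanar cyclopropane bond C11–C4, so that C4 shifts from C11 to C10 as the C11 carbonyl forms. The closest known reaction type is the epoxidation-triggered semipinacol ring expansion of 1-alkenylcyclopropanols to 2-(1-hydroxyalkyl)cyclobutanones. The one ring closed, cyclobutanone C11–C10–C4–C5, arises by this 1,2-alkyl shift (formally an exo-tet opening of the epoxide at C10 by the C11–C4 σ bond), which turns the fused bicyclo[5.1.0] skeleton into the bridged bicyclo[4.1.1]octanone. C9 is set by the hydroxyl-directed oxygen delivery (syn to C11–OH, anti to C4), C10 by inversion at the epoxide carbon as C4 enters opposite the oxygen, and C4 migrates with retention. The step needs opening at the tertiary, cyclopropylcarbinyl C10 and migration of C4 in preference to the ring-fusion carbon C5; both follow from the directed epoxide face, because only C11–C4 lies anti to the C10–O bond while C11–C5 sits near the ring plane. Release of cyclopropane strain and formation of the carbonyl group drive the shift.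

Step 12
Reactants: 18 hydroxy cyclobutanone; 19 isovaleric anhydride
Product: 20 C9 isovalerate
Conditions: 19, DMAP, Et3N, CH2Cl2, rt
Reagents that add atoms: isovaleric anhydride (19), CC(C)CC(=O)OC(=O)CC(C)C
Why: DMAP-catalysed acyl transfer esterifies the only free hydroxyl, and because C10 is quaternary the β-acyloxy ketone cannot eliminate.

Step 13
Reactants: 20 keto ester; 21 (methoxymethyl)triphenylphosphonium chloride
Product: 22 C11 methoxymethylene enol ether (mixture of enol ether geometries)
Conditions: 21, KN(SiMe3)2, THF, 0 °C; then 20, 0 °C to rt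
Reagents that add atoms: (methoxymethyl)triphenylphosphonium chloride (21), COC[P+](c1ccccc1)(c1ccccc1)c1ccccc1.[Cl-]
Why: Wittig methoxymethylenation should succeed because the strained cyclobutanone is highly electrophilic and cannot enolise toward its bridgeheads, while the ylide leaves the ester alone.

Step 14
Reactants: 22 enol ether
Product: 23 diol (C7β–OH and C3–OH free)
Conditions: TBAF, AcOH (1:1), THF, 0 °C to rt
Reagents that add atoms: none
Why: Fluoride desilylation frees both hydroxyls; the acetic acid buffer keeps the alkoxide concentration low so that the C9 ester does not migrate to the syn C7 oxygen, and the enol ether is inert to fluoride.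

Step 15
Reactants: 23 diol
Product: 24 C7 ketone
Conditions: Dess–Martin periodinane, pyridine, CH2Cl2, 0 °C
Reagents that add atoms: none
Why: Dess–Martin oxidation of the only secondary alcohol erases the relay stereocentre, the tertiary alcohol cannot be oxidised and the pyridine buffer protects the enol ether.

Step 16
Reactants: 24 hydroxy ketone
Product: 25 isopropenyl ketone
Conditions: Burgess reagent (methyl N-(triethylammoniosulfonyl)carbamate), benzene, 50 °C
Reagents that add atoms: none
Why: Burgess dehydration (syn elimination through the sulfamate ester) of the tertiary alcohol should go toward a methyl group, favoured statistically and because the alternative would put a tetrasubstituted alkene on the strained bridge carbon C4.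

Step 17
Reactants: 25 ketone
Product: 26 (7R)-alcohol (C7–OH on the α face, anti to the C9 ester)
Conditions: (S)-2-methyl-CBS-oxazaborolidine [(S)-1-methyl-3,3-diphenyltetrahydro-1H,3H-pyrrolo[1,2-c][1,3,2]oxazaborole] (20 mol%), catecholborane, toluene, −78 to −40 °C
Reagents that add atoms: none
Why: Corey–Bakshi–Shibata reduction distinguishes the quaternary C6 flank from the methylene C8 flank and should deliver hydride to the β face to give the (7R) carbinol under reagent control, while catecholborane at low temperature spares the ester, enol ether and isopropenyl groups.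

Step 18
Reactants: 26 alcohol; 27 angelic acid
Product: 28 C7 angelate
Conditions: 27, 2,4,6-trichlorobenzoyl chloride, Et3N, toluene, rt; then 26, 80 °C
Reagents that add atoms: angelic acid (27), C/C=C(/C)C(O)=O
Why: Yamaguchi-type mixed-anhydride esterification without a nucleophilic catalyst transfers the (Z)-2-methylbut-2-enoyl group to hindered secondary alcohols without isomerisation to the tiglate.

Step 19
Reactants: 28 enol ether diester
Product: 30 aldehyde with the formyl group on C11 anti to the four-carbon bridge, via syn-formyl epimer 29 (not isolated)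
Conditions: 1 M HCl, THF, 0 °C to rt; then DBU (0.2 equiv), CH2Cl2, rt
Reagents that add atoms: water, O
Why: Acid hydrolysis of the enol ether gives the C1 aldehyde, and enolisation should equilibrate C11 toward the epimer with the formyl group anti to the four-carbon bridge, because the syn position lies in the cleft under that bridge between a C6 methyl and the C9 acyloxy group; any syn epimer left is unreactive in step 20 and can be re-equilibrated.

Step 20
Reactants: 30 aldehyde
Product: 31 tricyclic ene adduct (C1 carbinol of either configuration, exo-methylene on C3)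
Conditions: Me2AlCl (1.5 equiv), CH2Cl2, −78 to −20 °C
Reagents that add atoms: none
Why: Lewis acid-promoted type-two intramolecular carbonyl-ene reaction: the formyl group on C11 and the isopropenyl group on C4 are held syn-1,3 across the folded cyclobutane, the alkene terminus C2 bonds to C1 as a methyl hydrogen passes to oxygen, and the six-membered ring C11–C1–C2–C3–C4–C5 closes without a free cation beside the cyclobutane.

Step 21
Reactants: 31 ene adduct
Product: 33 CNP0240547.2 (target), via exo-methylene ketone 32 (not isolated)
Conditions: Dess–Martin periodinane, pyridine, CH2Cl2, 0 °C to rt; then DBU (0.3 equiv), rt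
Reagents that add atoms: none
Why: Dess–Martin oxidation gives the β,γ-unsaturated ketone, whose doubly activated C2 hydrogens let mild base move the alkene into conjugation (the verbenone-type enone is the thermodynamic isomer) under conditions that should leave the angelate geometry intact.

**Compound list**

1 | (R)-(−)-carvone | CC1=CC[C@H](CC1=O)C(C)=C | starting material
2 | carvone hydrobromide, (5R)-5-(2-bromopropan-2-yl)-2-methylcyclohex-2-en-1-one | CC1=CC[C@H](CC1=O)C(C)(C)Br | intermediate
3 | car-3-en-2-one, cis-fused 3,7,7-trimethylbicyclo[4.1.0]hept-3-en-2-one | CC1=CC[C@@H]2[C@H](C1=O)C2(C)C | intermediate (not isolated)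
4 | eucarvone, 2,6,6-trimethylcyclohepta-2,4-dien-1-one | CC1=CC=CC(C)(C)CC1=O | intermediate
5 | (4S,5R)-4,5-epoxy-2,6,6-trimethylcyclohept-2-en-1-one | CC1=C[C@@H]2O[C@@H]2C(C)(C)CC1=O | intermediate
6 | (5S)-5-hydroxy-2,6,6-trimethylcyclohept-2-en-1-one | O[C@H]1CC=C(C)C(=O)CC1(C)C | intermediate
7 | (5S)-5-(tert-butyldimethylsilyloxy)-2,6,6-trimethylcyclohept-2-en-1-one | CC(C)(C)[Si](C)(C)O[C@H]1CC=C(C)C(=O)CC1(C)C | intermediate
8 | lithium cross-conjugated dienolate of 7 (C11–OLi, C11=C5) | CC(C)(C)[Si](C)(C)O[C@H]1CC=C(C)C(O[Li])=CC1(C)C | intermediate (not isolated)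
9 | trimethylsilyl dienol ether of 7 (C11–OTMS, C11=C5, C9=C10) | CC(C)(C)[Si](C)(C)O[C@H]1CC=C(C)C(O[Si](C)(C)C)=CC1(C)C | intermediate
10 | ethyl diazoacetate | CCOC(=O)C=[N+]=[N-] | starting material
11 | ethyl 5β-(tert-butyldimethylsilyloxy)-2,6,6-trimethyl-1β-(trimethylsilyloxy)bicyclo[5.1.0]oct-2-ene-8-exo-carboxylate (cyclopropane carbon C4 on the α face) | CC(C)(C)[Si](C)(C)O[C@H]1CC=C(C)[C@]2(O[Si](C)(C)C)[C@@H](C(=O)OCC)[C@@H]2C1(C)C | intermediate
12 | methylmagnesium bromide | C[Mg]Br | starting material
13 | methyl ketone from the first Grignard addition to 11 (C4–COCH3) | CC(C)(C)[Si](C)(C)O[C@H]1CC=C(C)[C@]2(O[Si](C)(C)C)[C@@H](C(C)=O)[C@@H]2C1(C)C | intermediate (not isolated)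
14 | tertiary alcohol (C4–C(CH3)2OH, exo) | CC(C)(C)[Si](C)(C)O[C@H]1CC=C(C)[C@]2(O[Si](C)(C)C)[C@@H](C(C)(C)O)[C@@H]2C1(C)C | intermediate
15 | triethylsilyl ether of 14 | CC(C)(C)[Si](C)(C)O[C@H]1CC=C(C)[C@]2(O[Si](C)(C)C)[C@@H](C(C)(C)O[Si](CC)(CC)CC)[C@@H]2C1(C)C | intermediate
16 | key-step precursor, 5β-(tert-butyldimethylsilyloxy)-2,6,6-trimethyl-8-exo-[2-(triethylsilyloxy)propan-2-yl]bicyclo[5.1.0]oct-2-en-1β-ol | CC(C)(C)[Si](C)(C)O[C@H]1CC=C(C)[C@]2(O)[C@@H](C(C)(C)O[Si](CC)(CC)CC)[C@@H]2C1(C)C | intermediate
17 | C9–C10 β-epoxide of 16 (syn to the C11 hydroxyl) | CC(C)(C)[Si](C)(C)O[C@H]1C[C@H]3O[C@@]3(C)[C@]2(O)[C@@H](C(C)(C)O[Si](CC)(CC)CC)[C@@H]2C1(C)C | intermediate (not isolated)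
18 | key-step product, 2β-hydroxy-4β-(tert-butyldimethylsilyloxy)-1,5,5-trimethyl-7-[2-(triethylsilyloxy)propan-2-yl]bicyclo[4.1.1]octan-8-one | CC(C)(C)[Si](C)(C)O[C@H]1C[C@@H](O)[C@@]3(C)C(=O)[C@H]([C@@H]3C(C)(C)O[Si](CC)(CC)CC)C1(C)C | intermediate
19 | isovaleric anhydride | CC(C)CC(=O)OC(=O)CC(C)C | starting material
20 | C9 isovalerate of 18 | CC(C)(C)[Si](C)(C)O[C@H]1C[C@@H](OC(=O)CC(C)C)[C@@]3(C)C(=O)[C@H]([C@@H]3C(C)(C)O[Si](CC)(CC)CC)C1(C)C | intermediate
21 | (methoxymethyl)triphenylphosphonium chloride | COC[P+](c1ccccc1)(c1ccccc1)c1ccccc1.[Cl-] | starting material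
22 | C11 methoxymethylene enol ether (both enol ether geometries) | CC(C)(C)[Si](C)(C)O[C@H]1C[C@@H](OC(=O)CC(C)C)[C@@]3(C)C(=COC)[C@H]([C@@H]3C(C)(C)O[Si](CC)(CC)CC)C1(C)C | intermediate
23 | diol (C7β–OH, C3–OH) | O[C@H]1C[C@@H](OC(=O)CC(C)C)[C@@]3(C)C(=COC)[C@H]([C@@H]3C(C)(C)O)C1(C)C | intermediate
24 | C7 ketone with tertiary C3–OH | O=C1C[C@@H](OC(=O)CC(C)C)[C@@]3(C)C(=COC)[C@H]([C@@H]3C(C)(C)O)C1(C)C | intermediate
25 | C7 ketone with isopropenyl on C4 | O=C1C[C@@H](OC(=O)CC(C)C)[C@@]3(C)C(=COC)[C@H]([C@@H]3C(C)=C)C1(C)C | intermediate
26 | (7R)-alcohol (C7–OH α, anti to the C9 ester) | O[C@@H]1C[C@@H](OC(=O)CC(C)C)[C@@]3(C)C(=COC)[C@H]([C@@H]3C(C)=C)C1(C)C | intermediate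
27 | angelic acid, (Z)-2-methylbut-2-enoic acid | C/C=C(/C)C(O)=O | starting material
28 | C7 angelate, C9 isovalerate, C11 enol ether | C/C=C(/C)C(=O)O[C@@H]1C[C@@H](OC(=O)CC(C)C)[C@@]3(C)C(=COC)[C@H]([C@@H]3C(C)=C)C1(C)C | intermediate
29 | C11-epimeric aldehyde (formyl syn to the four-carbon bridge) | C/C=C(/C)C(=O)O[C@@H]1C[C@@H](OC(=O)CC(C)C)[C@@]3(C)[C@@H](C=O)[C@H]([C@@H]3C(C)=C)C1(C)C | intermediate (not isolated)
30 | aldehyde (formyl on C11 anti to the four-carbon bridge, syn to the isopropenyl group on C4) | C/C=C(/C)C(=O)O[C@@H]1C[C@@H](OC(=O)CC(C)C)[C@@]3(C)[C@H](C=O)[C@H]([C@@H]3C(C)=C)C1(C)C | intermediate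
31 | tricyclic ene adduct (C1–OH of either configuration, C3 exo-methylene) | C/C=C(/C)C(=O)O[C@@H]1C[C@@H](OC(=O)CC(C)C)[C@@]2(C)[C@@H]3C(O)CC(=C)[C@H]2[C@@H]3C1(C)C | intermediate
32 | tricyclic β,γ-unsaturated ketone (C1 ketone, C3 exo-methylene) | C/C=C(/C)C(=O)O[C@@H]1C[C@@H](OC(=O)CC(C)C)[C@@]2(C)[C@@H]3C(=O)CC(=C)[C@H]2[C@@H]3C1(C)C | intermediate (not isolated)
33 | CNP0240547.2 | C/C=C(/C)C(=O)O[C@@H]1C[C@@H](OC(=O)CC(C)C)[C@@]2(C)[C@@H]3C(=O)C=C(C)[C@H]2[C@@H]3C1(C)C | target

**Step count and risks**

Total step count: 21. Longest linear sequence: 21 steps (1 to 33).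

Steps most likely to fail:

Step 7. What may go wrong: the remote C7 silyloxy group may discriminate the two faces of the enol silane too weakly, the ester may be delivered endo, or the carbene may add to the C9=C10 alkene. Fallback (reagent control in place of substrate control): setting out from 9, the cyclopropanation is run with tert-butyl diazoacetate and CuOTf carrying 2,2'-isopropylidenebis(4-tert-butyl-2-oxazoline), the ligand enantiomer being chosen to reinforce the substrate bias and the bulky ester to enforce exo delivery. This gives the tert-butyl ester F1, and excess MeLi converts F1 into the tertiary alcohol 14, where the route is rejoined.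

Step 11. What may go wrong: one-electron oxidation of the cyclopropanolate by the vanadium peroxo species, leading to β-scission of the three-membered ring, or epoxide opening without the 1,2-shift. Fallback (two-electron oxidant, oxidation and shift decoupled): setting out from 16, hydrogen-bond-directed peracid epoxidation (mCPBA, NaHCO3, CH2Cl2, 0 °C; Henbest-type) gives the epoxy cyclopropanol 17, which is isolated. A separate treatment with a mild Lewis acid (MgBr2·OEt2 or BF3·OEt2, CH2Cl2, −78 °C) then triggers the shift to 18, where the route is rejoined.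

Step 20. What may go wrong: ionisation beside the cyclobutane under the Lewis acid with Wagner–Meerwein ring expansion, or Lewis acid-induced loss of the angelate geometry. Fallback (neutral C–C bond formation): setting out from 30, Nozaki–Hiyama–Kishi vinylation (vinyl bromide, CrCl2, catalytic NiCl2, DMF) gives the vinyl carbinol F2. Ring-closing metathesis between the vinyl and isopropenyl groups with the second-generation Grubbs catalyst gives the cyclohexenol F3, and oxidation of this allylic alcohol with MnO2 gives the target 33 directly.

Further compounds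

F1 | step 7 | tert-butyl ester analogue of 11 | CC(C)(C)[Si](C)(C)O[C@H]1CC=C(C)[C@]2(O[Si](C)(C)C)[C@@H](C(=O)OC(C)(C)C)[C@@H]2C1(C)C
F0 | step 11 | none | none
F2 | step 20 | vinyl carbinol from 30 (C1–OH of either configuration) | C/C=C(/C)C(=O)O[C@@H]1C[C@@H](OC(=O)CC(C)C)[C@@]3(C)[C@H](C(O)C=C)[C@H]([C@@H]3C(C)=C)C1(C)C
F3 | step 20 | tricyclic allylic alcohol (C1–OH, C2=C3) | C/C=C(/C)C(=O)O[C@@H]1C[C@@H](OC(=O)CC(C)C)[C@@]2(C)[C@@H]3C(O)C=C(C)[C@H]2[C@@H]3C1(C)C
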